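The numbers were drawn at random within sensible limits; the result is computed.

The constants show two steps that consume the same starting material and partner. The first needs the catalyst and gives it back, while the second climbs more steeply with temperature, its activation energy being higher by 28.0 kJ mol⁻¹.

    starting material + partner + catalyst → catalyst + target (k1 = 530 L² mol⁻² min⁻¹, Ea1 = 38.0 kJ mol⁻¹)
    starting material + partner → uncatalysed product (k2 = 0.13 L mol⁻¹ min⁻¹, Ea2 = 66.0 kJ mol⁻¹)
    solid substrate ⇌ starting material, rate k3*(cs3 - [starting material]) while solid is left; crystals form when [starting material] > cs3 (cs3 = 0.074 M, k3 = 0.093 min⁻¹)
    (constants at −20 °C)

| setting | birch | maple | cedar | ash |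
|---|---|---|---|---|
| solid substrate | 0.20 M | 0.20 M | 0.20 M | 0.20 M |
| partner | 0.260 M | 0.260 M | 0.260 M | 0.260 M |
| catalyst | 1.0 mM | 1.0 mM | 1.0 mM | 1.0 mM |
| temperature | −5 °C |  | 10 °C | −20 °C |
| time | 2.0 h | 2.0 h | 2.0 h | 2.0 h |
| remark |  | at 10 °C until 40 min, from then on at −20 °C |  |  |

- as a solid, counted per litre of solution: solid substrate
- constants are those at −20 °C; use the activation energies for any other temperature
- at the start none of the solid substrate is in solution
- what has only dissolved of solid substrate counts as not reacted

1. the flask with the highest share of target in all that became target or uncatalysed product ("all alike" if they lie within 1.5 percentage points) (birch / maple / cedar / ash / all alike)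
2. share of target in all that became target or uncatalysed product, birch
3. share of target in all that became target or uncatalysed product, maple
4. share of target in all that became target or uncatalysed product, cedar
5. share of target in all that became target or uncatalysed product, ash

I divided the rate of the first step by the rate of the second. Starting material and partner stand in both rates and cancel, and time goes with them. What remained I called the split, or selectivity factor, which at −20 °C is 4.08: the target made per uncatalysed product made at any moment, equal to the first constant times the catalyst concentration, divided by the second constant. The share of target is then the split divided by one plus the split. Correcting the split for temperature with the difference in activation energies, I set up this small table: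

- ash, −20 °C: split 4.08, share 80.3%
- birch, −5 °C: split 1.94, share 66.0%
- cedar, 10 °C: split 0.996, share 49.9%

Reading down, the split falls as the flask gets warmer. From the coldest flask to the hottest, the first step speeds up 6.8 times and the second 28 times, so ash stands higher than the other two rows.

Maple has no row of its own, since it starts as cedar and is cooled at 40 min. Its place depends on how much of the charge, solid or dissolved, is still unreacted by then. No activation energy is given for the dissolving, and if dissolved starting material stays far under its solubility of 0.074 M, the solid feeds in at 0.00688 M min⁻¹. The charge then takes about 29.1 min, which is shorter than the time before cooling, so I put maple at cedar's 49.9%.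

The forecast gave 66% for birch, 50% for maple, 49.9% for cedar and 80.3% for ash, with ash highest, and held that in maple “the later cooling has almost nothing left to act on”.

The simulation gave 66.0% for birch, 49.9% for maple, 49.9% for cedar and 80.3% for ash, with ash highest.

In maple, at 0.256 h, starting material was being made 1.03 times as fast as it was used, and half of the dissolving was done by 0.256 h, while the flask still stood at 10 °C. When maple was cooled at 0.667 h, solid substrate stood at 0% and starting material at 0.115% of the charge, and that rest, taken at ash's share, reckons to a shift of 0.035 percentage points in maple. One more flask, like maple but with 2.5 × 10⁻⁴ M of catalyst, has its warm split cut to 0.249, which reckons to a share of 19.9%, and it gave 20.1%.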